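## Structural features

2,3-Dehydrosilychristin joins a 3,5,7-trihydroxychromone (rings A and C, primed locants) through C2' to C5 of a 2,3-dihydrobenzofuran (benzo ring B fused to dihydrofuran ring D). Ring D carries a 4-hydroxy-3-methoxyphenyl group (ring E, double-primed locants) at C2 and a hydroxymethyl group at C3. These two neighbouring centres, (2R) and (3S), are trans and are the only stereocentres. Ring B is 1,2,3,5-tetrasubstituted: C3a and C7a belong to ring D, C7 next to the ring oxygen bears a free hydroxyl, and C5, para to O1, bears the chromone. The fragile points are the benzylic C2–O1 ether (a para-oxybenzyl aryl ether that ionises in acid and can be hydrogenolysed), the electron-rich flavonol with its enolic 3'-hydroxyl, and four phenols plus a primary alcohol that need a short protecting-group plan. The real difficulty is ring B: three contiguous substituents, two of them different oxygens, together with absolute and relative control of the C2/C3 diad. The key step uses the vicinal pair O1–C7a / HO–C7. This is the pattern left when an oxygen nucleophile and an oxygen electrophile end up on the two carbons of a C7a–C7 aryne. Because O1 is tied to C3a through C2 and C3, the nucleophilic half can be made intramolecular and closes ring D at the same time.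

## Logic of the disconnections

**28 from 27.** Cut: the four aryl O–benzyl bonds (C7, C5', C7', C4''). Reason: the phenols cannot pass through base, peroxide and organolithium chemistry, and benzyl leaves under neutral conditions that spare the acid-labile C2–O1 ether. Gain: every earlier compound is non-ionisable and soluble. Demand: the hydrogenolysis must stop before the benzylic C2–O1 bond or C2'=C3' is touched.

**27 from 25.** Cut: O1'–C2' and C3'–OH. Reason: a 2'-hydroxy enone is turned into the 3-hydroxychromone in one oxidative operation. Gain: ring C and its hydroxyl disappear. Demand: six-ring closure must win over five-ring (aurone) closure, which the alkoxy group flanking the carbonyl on ring A makes a real competitor.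

**25 from 22 and 24; 24 from 23.** Cut: C2'=C3'. Reason: an aldol condensation between a non-enolisable aldehyde and a methyl ketone. Gain: the molecule falls into two halves of similar size, and this is the convergent point. Demand: aqueous base must leave ring D untouched (neither C2–H nor C3–H is acidified by the C5 carbonyl, which is meta to C3a). 24 comes from 23 by cutting two O–benzyl bonds and relies on the chelated hydroxyl staying free.

**22 from 21, 20 and 19.** No skeletal bond is cut. The C5 formyl goes back to hydroxymethyl and then to its silyl ether, the C3 hydroxymethyl to its silyl ether, and the C7 benzyl ether to the phenol. Reason: no carbonyl may be present in the organolithium step and both primary oxygens must be capped there. Demand: oxidation of the benzylic alcohol in the presence of the aliphatic one.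

**19 from 14 (key).** Cut: O1–C7a and C7–OH. Reason: both oxygens of ring B are put on a C7a–C7 aryne, one as the tethered alkoxide and one as borate followed by peroxide. Gain: ring D and the awkward dioxygenation are replaced by a bromofluoroarene, and the diad moves to an open chain where an aldol can set it. Demand: Br at C7a and F at C7, a free secondary alcohol, no electrophilic group anywhere, and a primary-oxygen protecting group that does not migrate to the alkoxide.

**14 from 13 from 12.** Cut: two O–Si bonds. Both hydroxymethyl groups are then traced to carbonyls, the C3 one to the imide and the C5 one to a methyl ester. Reason: one hydride reagent reduces both and releases the auxiliary, so the C5 carbon needs no separate redox or protection steps. An acetal at C5 was rejected because it costs three extra steps and would have to face the boron triflate. Demand: silylation must distinguish primary from secondary hydroxyl.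

**12 from 9 and 10.** Cut: C2–C3 of the future ring D. Reason: a single auxiliary-controlled syn aldol sets both centres, and syn in the open chain corresponds to trans in the ring because the later closure breaks no bond at either carbon. Gain: two achiral aromatic halves. Demand: Z-enolate geometry, the (R)-auxiliary, and no retro-aldol at the doubly activated α-carbon.

**9 from 6 and 7.** Cut: the N–acyl bond. Demand: mild acylation that leaves the methyl ester alone.

**6 from 5 from 4.** Cut: C3a–CH2. Reason: ester α-arylation with a zinc enolate. The tert-butyl/methyl pair keeps the two carboxyl carbons distinct. Demand: coupling at C–I and not at the neighbouring C–Br.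

**4 from 2 from 1.** Cut: C7a–Br (back to C–N) and C3a–I (back to C–H). Reason: the amino group of 1 first directs iodination to its only free ortho position and is then exchanged for bromine. Fluorine and the C5 carbon are already in place. Demand: clean diazotisation of a weakly basic, doubly ortho-substituted aniline.

## Other disconnections considered

**Alternative 1:** The cut is C4'–C4a' of ring C. In the forward sense the acrylic acid A1 (carboxyl cis to the 3,5-bis(benzyloxy)phenoxy group) is activated with trifluoroacetic anhydride and acylates the ortho carbon of its own phloroglucinol-type ring, giving the fully benzylated flavonol A2; one hydrogenolysis would then give the target.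
- In favour: the attacked ring is symmetric, so there is no regiochemical question. The 3'-oxygen is built in, so the aurone problem of a chalcone oxidation cannot arise. On this point it is better than the chosen endgame. The final deprotection is equal.
- Against: it is an endgame cut only. It says nothing about ring D, ring B or the diad, so a full dihydrobenzofuran synthesis (possibly the aryne route itself) is still needed before it.
- Against: A1 is a tetrasubstituted β-aryloxy-α-alkoxy acrylic acid with no obvious geometry-defined preparation.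
- Against: the liberated trifluoroacetic acid meets the C2–O1 para-oxybenzyl ether, where ionisation would scramble C2. The primary alcohol also has to be benzylated, one more protecting group.
- Comparison: structurally it addresses rings A and C, the chosen plan ring B and ring D, so the two are not in competition for the hard part. Mechanistically it is an electrophilic substitution under acid, against anionic chemistry under base. In steps it is expected to be longer, because A1 needs several operations where condensation plus oxidation needs two.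

**Alternative 2:** The cuts are C2–C3 and O1–C2. In the forward sense Cs2CO3 converts the sulfonyl phenol A3 into an ortho-quinone methide, and the benzylide from the C2-symmetric thiolanium salt A4 adds to the methide carbon. The phenoxide then displaces the thiolane to give the trans ring A5. The antipode of A4 would be taken if the sense of induction required it.
- In favour: two bonds and both stereocentres form in one convergent step. The trans relationship follows from the anti addition and displacement (equal to the chosen plan). Both ring B oxygens are present from the start, so no aryne, no cryogenic organolithium and no oxygenation step are needed. On convergence and on steps to ring D it is the better plan.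
- Against: absolute control rests on face selection by a stoichiometric chiral sulfonium ylide. This is far less predictable for a new substrate than a chair-like boron aldol.
- Against: the quinone methide carries CH2OSi on the methide carbon. It can tautomerise to the 2-vinylphenol, and the sulfonyl carbanion can expel silyloxide.
- Against: the C5 bromine still has to be turned into the aldehyde, which costs one more step before the same endgame.
- Comparison: it is equal on diastereocontrol, better on step count and on the origin of the C7 oxygen, and weaker on certainty of the absolute configuration and on the stability of the reactive intermediate.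

**Alternative 3:** The cut is C3–C3a. In the forward sense PhI(OH)OTs in methanol activates C3=C4 of the (R)-chromene A6. Ring B carbon C4a shifts from C4 to C3 and the old C4 is left as a dimethyl acetal on the contracted ring A7.
- In favour: only one stereocentre has to be made beforehand, and C3 is set relative to it during the shift. The side-chain carbon arrives at the aldehyde level. No metal and no auxiliary are used. As in Alternative 2, both ring B oxygens are present from the start, which is a point in its favour over the chosen plan.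
- Against: ring E and ring B are themselves substrates for trivalent iodine.
- Against: 2-aryl-2H-chromenes lose configuration at C2 by ionisation or by electrocyclic opening to the quinone methide.
- Against: simple 3,4-dimethoxylation competes with the shift.
- Against: the trans outcome requires attack of the iodane anti to the C2 aryl group followed by migration with inversion.
- Against: the unmasked α-aryl aldehyde is prone to β-elimination of the phenoxide.
- Against: A6 needs an enantioselective synthesis, and acetal hydrolysis, reduction and conversion of bromine to formyl follow.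
- Comparison: it is equal at best on step count, more elegant in how C3 is set, and weaker on functional-group tolerance and on the safety of the C2 configuration.

Key step: step 9

Assumption: 4-benzyloxy-3-methoxybenzaldehyde (10) and the Reformatsky reagent ClZnCH2CO2t-Bu are used as bought; each is otherwise one routine operation away (O-benzylation of vanillin; zinc insertion into tert-butyl chloroacetate).

## Route

Step 1
Reactants: 1 methyl 4-amino-3-fluorobenzoate
Product: 2 methyl 4-amino-3-fluoro-5-iodobenzoate
Conditions: NIS, CF3CO2H (cat.), MeCN, rt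
Reagents that add atoms: N-iodosuccinimide, O=C1CCC(=O)N1I
Why: Electrophilic aromatic iodination; the amino group is the strongest director, its para position is blocked by the ester and one ortho position by fluorine, so iodine should enter only at C5.

Step 2
Reactants: 2 methyl 4-amino-3-fluoro-5-iodobenzoate
Product: 4 methyl 4-bromo-3-fluoro-5-iodobenzoate, via arenediazonium salt 3 (not isolated)
Conditions: t-BuONO, CuBr2, MeCN, 0 → 60 °C
Reagents that add atoms: copper dibromide, Br[Cu]Br
Why: Sandmeyer bromination under aprotic conditions; alkyl nitrite diazotisation suits a weakly basic, doubly ortho-substituted aniline, the aryl radical takes bromine from CuBr2, and the ester, fluoride and iodide are inert.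

Step 3
Reactants: 4 methyl 4-bromo-3-fluoro-5-iodobenzoate
Product: 5 methyl 4-bromo-3-(2-tert-butoxy-2-oxoethyl)-5-fluorobenzoate
Conditions: ClZnCH2CO2t-Bu (1.1 equiv), Pd2(dba)3 (1 mol %), XPhos (4 mol %), THF, rt
Reagents that add atoms: 2-tert-butoxy-2-oxoethylzinc chloride, Cl[Zn]CC(=O)OC(C)(C)C
Why: Negishi coupling of a Reformatsky reagent (ester α-arylation); zerovalent palladium inserts into C–I much faster than into the doubly flanked C–Br, the zinc enolate does not attack the methyl ester, and the two carboxyl carbons end up as different esters.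

Step 4
Reactants: 5 methyl 4-bromo-3-(2-tert-butoxy-2-oxoethyl)-5-fluorobenzoate
Product: 6 2-[2-bromo-3-fluoro-5-(methoxycarbonyl)phenyl]acetic acid
Conditions: CF3CO2H, CH2Cl2, rt
Reagents that add atoms: none
Why: Acidolysis of the tert-butyl ester by loss of isobutene; the methyl benzoate and both aryl halides are untouched.

Step 5
Reactants: 6 2-[2-bromo-3-fluoro-5-(methoxycarbonyl)phenyl]acetic acid; 7 (R)-4-benzyl-2-oxazolidinone
Product: 9 methyl 3-{2-[(4R)-4-benzyl-2-oxo-1,3-oxazolidin-3-yl]-2-oxoethyl}-4-bromo-5-fluorobenzoate, via mixed pivalic anhydride 8 (not isolated)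
Conditions: t-BuCOCl, Et3N, THF, −20 °C; then 7, LiCl, −20 °C → rt
Reagents that add atoms: none
Why: N-acylation of the oxazolidinone through the mixed anhydride with LiCl activation; attack goes to the less hindered arylacetyl carbonyl, no strong base is needed and the methyl ester is not touched.

Step 6
Reactants: 9 methyl 3-{2-[(4R)-4-benzyl-2-oxo-1,3-oxazolidin-3-yl]-2-oxoethyl}-4-bromo-5-fluorobenzoate; 10 4-benzyloxy-3-methoxybenzaldehyde
Product: 12 (4R)-4-benzyl-3-[(2R,3R)-3-(4-benzyloxy-3-methoxyphenyl)-2-(2-bromo-3-fluoro-5-methoxycarbonylphenyl)-3-hydroxypropanoyl]-1,3-oxazolidin-2-one, via Z boron enolate 11 (not isolated)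
Conditions: Bu2BOTf, i-Pr2NEt, CH2Cl2, −78 → 0 °C; 10, −78 → 0 °C; pH 7 buffer, MeOH, H2O2, 0 °C
Reagents that add atoms: none
Why: Evans syn-aldol; soft enolisation gives the Z boron enolate 11, which adds through a closed Zimmerman–Traxler chair on the enolate face away from the benzyl group of the (R)-auxiliary and so sets the acyl chain as (2R,3R), syn, the diad that becomes trans C2/C3 of ring D.

Step 7
Reactants: 12 (4R)-4-benzyl-3-[(2R,3R)-3-(4-benzyloxy-3-methoxyphenyl)-2-(2-bromo-3-fluoro-5-methoxycarbonylphenyl)-3-hydroxypropanoyl]-1,3-oxazolidin-2-one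
Product: 13 (1R,2S)-1-(4-benzyloxy-3-methoxyphenyl)-2-[2-bromo-3-fluoro-5-(hydroxymethyl)phenyl]propane-1,3-diol
Conditions: LiBH4 (excess), MeOH, THF, 0 → 40 °C
Reagents that add atoms: none
Why: Hydride reduction; LiBH4 attacks the exocyclic imide carbonyl first and releases 7, and in excess it also reduces the electron-poor methyl benzoate, so both hydroxymethyl groups arise in one operation without touching either stereocentre (the 2S descriptor reflects only the changed priorities).

Step 8
Reactants: 13 (1R,2S)-1-(4-benzyloxy-3-methoxyphenyl)-2-[2-bromo-3-fluoro-5-(hydroxymethyl)phenyl]propane-1,3-diol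
Product: 14 (1R,2S)-1-(4-benzyloxy-3-methoxyphenyl)-2-[2-bromo-3-fluoro-5-(triisopropylsilyloxymethyl)phenyl]-3-(triisopropylsilyloxy)propan-1-ol
Conditions: i-Pr3SiCl (2.2 equiv), imidazole, DMF, 0 °C → rt
Reagents that add atoms: chlorotriisopropylsilane, CC(C)[Si](Cl)(C(C)C)C(C)C
Why: Silyl ether formation; the bulky chlorosilane should react only at the two primary hydroxyls and leave the hindered secondary benzylic alcohol free, and triisopropylsilyl is chosen because it resists base-induced O-to-O migration in step 9.

Step 9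
Reactants: 14 (1R,2S)-1-(4-benzyloxy-3-methoxyphenyl)-2-[2-bromo-3-fluoro-5-(triisopropylsilyloxymethyl)phenyl]-3-(triisopropylsilyloxy)propan-1-ol
Product: 19 (2R,3S)-2-(4-benzyloxy-3-methoxyphenyl)-3,5-bis(triisopropylsilyloxymethyl)-2,3-dihydro-1-benzofuran-7-ol, via dilithio species 15 (not isolated), via aryne alkoxide 16 (not isolated), via C7 aryllithium 17 (not isolated), via dimethyl boronate 18 (not isolated)
Conditions: n-BuLi (1.0 equiv), THF (0.02 M), −78 °C; t-BuLi (2.0 equiv), −78 °C; → −20 °C; B(OMe)3, −78 °C → rt; H2O2, NaOH aq., 0 °C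
Reagents that add atoms: hydrogen peroxide, OO
Why: n-BuLi forms the lithium alkoxide and t-BuLi exchanges the C7a bromine (the second equivalent destroys t-BuBr), giving 15. On warming 15 loses LiF and becomes the C7a–C7 aryne 16. The alkoxide adds in the plane of the aryne at C7a in a 5-exo-dig closure that forms O1–C7a and ring D and leaves the charge on C7 as aryllithium 17. B(OMe)3 captures 17 as boronate 18, and alkaline H2O2 converts C7–B into C7–O by the usual aryl shift from boron to oxygen. The closest known reaction type is the anionic aryne cyclisation of tethered heteroatom nucleophiles generated from ortho-halofluoroarenes with electrophilic quench of the new aryllithium, combined with the standard borylation–oxidation of aryllithiums. No stereocentre is formed and no bond to C2 or C3 is broken, so the (2R,3S) trans diad set by the aldol of step 6 is carried over unchanged. Regioselectivity is needed twice and the substrate secures it: Br at C7a next to F at C7 allows only the C7a–C7 aryne, and the tether from C3a lets the oxygen reach only C7a. Chemoselectivity against intermolecular addition is secured by leaving no alkyllithium or alkyl bromide in solution while the aryne lives, by dilution, and by the non-migrating silyl group that keeps the primary oxygen out of the ring closure.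

Step 10
Reactants: 19 (2R,3S)-2-(4-benzyloxy-3-methoxyphenyl)-3,5-bis(triisopropylsilyloxymethyl)-2,3-dihydro-1-benzofuran-7-ol
Product: 20 (2R,3S)-7-benzyloxy-2-(4-benzyloxy-3-methoxyphenyl)-3,5-bis(triisopropylsilyloxymethyl)-2,3-dihydro-1-benzofuran
Conditions: BnBr, K2CO3, DMF, rt
Reagents that add atoms: benzyl bromide, BrCc1ccccc1
Why: Williamson etherification of the phenol; the benzyl ether protects the electron-rich phenol from the oxidants of steps 12 and 15 and leaves with the other benzyl groups at the end.

Step 11
Reactants: 20 (2R,3S)-7-benzyloxy-2-(4-benzyloxy-3-methoxyphenyl)-3,5-bis(triisopropylsilyloxymethyl)-2,3-dihydro-1-benzofuran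
Product: 21 [(2R,3S)-7-benzyloxy-2-(4-benzyloxy-3-methoxyphenyl)-2,3-dihydro-1-benzofuran-3,5-diyl]dimethanol
Conditions: Bu4NF, THF, 0 °C → rt
Reagents that add atoms: none
Why: Fluoride-induced cleavage of both silyl ethers; benzyl ethers and ring D are inert.

Step 12
Reactants: 21 [(2R,3S)-7-benzyloxy-2-(4-benzyloxy-3-methoxyphenyl)-2,3-dihydro-1-benzofuran-3,5-diyl]dimethanol
Product: 22 (2R,3S)-7-benzyloxy-2-(4-benzyloxy-3-methoxyphenyl)-3-(hydroxymethyl)-2,3-dihydro-1-benzofuran-5-carbaldehyde
Conditions: MnO2 (activated, excess), CH2Cl2, rt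
Reagents that add atoms: none
Why: Chemoselective benzylic oxidation; MnO2 oxidises the C5 benzylic alcohol to the aldehyde and should leave the unactivated aliphatic primary alcohol alone, without over-oxidation.

Step 13
Reactants: 23 2',4',6'-trihydroxyacetophenone
Product: 24 1-[2,4-bis(benzyloxy)-6-hydroxyphenyl]ethan-1-one
Conditions: BnBr (2.05 equiv), K2CO3, DMF, rt
Reagents that add atoms: benzyl bromide, BrCc1ccccc1
Why: Williamson etherification; the para hydroxyl and one ortho hydroxyl are alkylated, while the remaining ortho hydroxyl is hydrogen-bonded to the carbonyl and much less nucleophilic.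

Step 14
Reactants: 22 (2R,3S)-7-benzyloxy-2-(4-benzyloxy-3-methoxyphenyl)-3-(hydroxymethyl)-2,3-dihydro-1-benzofuran-5-carbaldehyde; 24 1-[2,4-bis(benzyloxy)-6-hydroxyphenyl]ethan-1-one
Product: 25 (E)-1-[2,4-bis(benzyloxy)-6-hydroxyphenyl]-3-[(2R,3S)-7-benzyloxy-2-(4-benzyloxy-3-methoxyphenyl)-3-(hydroxymethyl)-2,3-dihydro-1-benzofuran-5-yl]prop-2-en-1-one
Conditions: KOH (aq., 50 %), EtOH–THF, rt
Reagents that add atoms: none
Why: Claisen–Schmidt condensation; the aldehyde has no α-hydrogen, dehydration of the aldol gives the E-enone, and the ring D hydrogens are not acidified because the carbonyl sits meta to C3a.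

Step 15
Reactants: 25 (E)-1-[2,4-bis(benzyloxy)-6-hydroxyphenyl]-3-[(2R,3S)-7-benzyloxy-2-(4-benzyloxy-3-methoxyphenyl)-3-(hydroxymethyl)-2,3-dihydro-1-benzofuran-5-yl]prop-2-en-1-one
Product: 27 5,7-bis(benzyloxy)-2-[(2R,3S)-7-benzyloxy-2-(4-benzyloxy-3-methoxyphenyl)-3-(hydroxymethyl)-2,3-dihydro-1-benzofuran-5-yl]-3-hydroxy-4H-chromen-4-one, via 3-hydroxyflavanone 26 (not isolated)
Conditions: H2O2 (30 %), NaOH aq., MeOH–THF, 0 °C → rt
Reagents that add atoms: hydrogen peroxide, OO
Why: Algar–Flynn–Oyamada oxidation; the 2'-phenoxide closes onto the enone β-carbon while hydroperoxide oxygenates the α-carbon to give 26, which the alkaline peroxide dehydrogenates to the flavonol; low temperature is chosen to favour six-ring over five-ring closure.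

Step 16
Reactants: 27 5,7-bis(benzyloxy)-2-[(2R,3S)-7-benzyloxy-2-(4-benzyloxy-3-methoxyphenyl)-3-(hydroxymethyl)-2,3-dihydro-1-benzofuran-5-yl]-3-hydroxy-4H-chromen-4-one
Product: 28 2,3-dehydrosilychristin
Conditions: H2 (1 atm), Pd/C (10 wt %), THF–MeOH, rt
Reagents that add atoms: none
Why: Catalytic hydrogenolysis of the four aryl benzyl ethers; the chromone C2'=C3' bond is a vinylogous ester and should not be reduced under these mild conditions, and the reaction is to be stopped at complete debenzylation to spare the benzylic C2–O1 bond.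

## Compound list

1 | methyl 4-amino-3-fluorobenzoate | COC(=O)c1ccc(N)c(F)c1 | starting material
2 | methyl 4-amino-3-fluoro-5-iodobenzoate | COC(=O)c1cc(F)c(N)c(I)c1 | intermediate
3 | 2-fluoro-6-iodo-4-(methoxycarbonyl)benzenediazonium bromide (not isolated) | COC(=O)c1cc(F)c([N+]#N)c(I)c1.[Br-] | intermediate
4 | methyl 4-bromo-3-fluoro-5-iodobenzoate | COC(=O)c1cc(F)c(Br)c(I)c1 | intermediate
5 | methyl 4-bromo-3-(2-tert-butoxy-2-oxoethyl)-5-fluorobenzoate | COC(=O)c1cc(F)c(Br)c(CC(=O)OC(C)(C)C)c1 | intermediate
6 | 2-[2-bromo-3-fluoro-5-(methoxycarbonyl)phenyl]acetic acid | COC(=O)c1cc(F)c(Br)c(CC(=O)O)c1 | intermediate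
7 | (R)-4-benzyl-2-oxazolidinone | O=C1N[C@H](Cc2ccccc2)CO1 | starting material
8 | mixed anhydride of 6 with pivalic acid (not isolated) | COC(=O)c1cc(F)c(Br)c(CC(=O)OC(=O)C(C)(C)C)c1 | intermediate
9 | methyl 3-{2-[(4R)-4-benzyl-2-oxo-1,3-oxazolidin-3-yl]-2-oxoethyl}-4-bromo-5-fluorobenzoate | COC(=O)c1cc(F)c(Br)c(CC(=O)N2[C@H](Cc3ccccc3)COC2=O)c1 | intermediate
10 | 4-benzyloxy-3-methoxybenzaldehyde | COc1cc(C=O)ccc1OCc1ccccc1 | starting material
11 | Z dibutylboron enolate of 9 (not isolated) | CCCCB(CCCC)O/C(=C\c1cc(C(=O)OC)cc(F)c1Br)N1[C@H](Cc2ccccc2)COC1=O | intermediate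
12 | (4R)-4-benzyl-3-[(2R,3R)-3-(4-benzyloxy-3-methoxyphenyl)-2-(2-bromo-3-fluoro-5-methoxycarbonylphenyl)-3-hydroxypropanoyl]-1,3-oxazolidin-2-one | COc1cc([C@H](O)[C@H](C(=O)N2[C@H](Cc3ccccc3)COC2=O)c2cc(C(=O)OC)cc(F)c2Br)ccc1OCc1ccccc1 | intermediate
13 | (1R,2S)-1-(4-benzyloxy-3-methoxyphenyl)-2-[2-bromo-3-fluoro-5-(hydroxymethyl)phenyl]propane-1,3-diol | COc1cc([C@H](O)[C@H](CO)c2cc(CO)cc(F)c2Br)ccc1OCc1ccccc1 | intermediate
14 | (1R,2S)-1-(4-benzyloxy-3-methoxyphenyl)-2-[2-bromo-3-fluoro-5-(triisopropylsilyloxymethyl)phenyl]-3-(triisopropylsilyloxy)propan-1-ol | COc1cc([C@H](O)[C@H](CO[Si](C(C)C)(C(C)C)C(C)C)c2cc(CO[Si](C(C)C)(C(C)C)C(C)C)cc(F)c2Br)ccc1OCc1ccccc1 | intermediate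
15 | lithium alkoxide of 14 carrying lithium in place of bromine at C7a (not isolated) | COc1cc([C@H](O[Li])[C@H](CO[Si](C(C)C)(C(C)C)C(C)C)c2cc(CO[Si](C(C)C)(C(C)C)C(C)C)cc(F)c2[Li])ccc1OCc1ccccc1 | intermediate
16 | C7a–C7 aryne lithium alkoxide (not isolated) | COc1cc([C@H](O[Li])[C@H](CO[Si](C(C)C)(C(C)C)C(C)C)C2=CC(CO[Si](C(C)C)(C(C)C)C(C)C)=CC#C2)ccc1OCc1ccccc1 | intermediate
17 | (2R,3S)-2-(4-benzyloxy-3-methoxyphenyl)-7-lithio-3,5-bis(triisopropylsilyloxymethyl)-2,3-dihydro-1-benzofuran (not isolated) | COc1cc([C@@H]2Oc3c([Li])cc(CO[Si](C(C)C)(C(C)C)C(C)C)cc3[C@H]2CO[Si](C(C)C)(C(C)C)C(C)C)ccc1OCc1ccccc1 | intermediate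
18 | dimethyl [(2R,3S)-2-(4-benzyloxy-3-methoxyphenyl)-3,5-bis(triisopropylsilyloxymethyl)-2,3-dihydro-1-benzofuran-7-yl]boronate (not isolated) | COc1cc([C@@H]2Oc3c(B(OC)OC)cc(CO[Si](C(C)C)(C(C)C)C(C)C)cc3[C@H]2CO[Si](C(C)C)(C(C)C)C(C)C)ccc1OCc1ccccc1 | intermediate
19 | (2R,3S)-2-(4-benzyloxy-3-methoxyphenyl)-3,5-bis(triisopropylsilyloxymethyl)-2,3-dihydro-1-benzofuran-7-ol | COc1cc([C@@H]2Oc3c(O)cc(CO[Si](C(C)C)(C(C)C)C(C)C)cc3[C@H]2CO[Si](C(C)C)(C(C)C)C(C)C)ccc1OCc1ccccc1 | intermediate
20 | (2R,3S)-7-benzyloxy-2-(4-benzyloxy-3-methoxyphenyl)-3,5-bis(triisopropylsilyloxymethyl)-2,3-dihydro-1-benzofuran | COc1cc([C@@H]2Oc3c(OCc4ccccc4)cc(CO[Si](C(C)C)(C(C)C)C(C)C)cc3[C@H]2CO[Si](C(C)C)(C(C)C)C(C)C)ccc1OCc1ccccc1 | intermediate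
21 | [(2R,3S)-7-benzyloxy-2-(4-benzyloxy-3-methoxyphenyl)-2,3-dihydro-1-benzofuran-3,5-diyl]dimethanol | COc1cc([C@@H]2Oc3c(OCc4ccccc4)cc(CO)cc3[C@H]2CO)ccc1OCc1ccccc1 | intermediate
22 | (2R,3S)-7-benzyloxy-2-(4-benzyloxy-3-methoxyphenyl)-3-(hydroxymethyl)-2,3-dihydro-1-benzofuran-5-carbaldehyde | COc1cc([C@@H]2Oc3c(OCc4ccccc4)cc(C=O)cc3[C@H]2CO)ccc1OCc1ccccc1 | intermediate
23 | 2',4',6'-trihydroxyacetophenone | CC(=O)c1c(O)cc(O)cc1O | starting material
24 | 1-[2,4-bis(benzyloxy)-6-hydroxyphenyl]ethan-1-one | CC(=O)c1c(O)cc(OCc2ccccc2)cc1OCc1ccccc1 | intermediate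
25 | (E)-1-[2,4-bis(benzyloxy)-6-hydroxyphenyl]-3-[(2R,3S)-7-benzyloxy-2-(4-benzyloxy-3-methoxyphenyl)-3-(hydroxymethyl)-2,3-dihydro-1-benzofuran-5-yl]prop-2-en-1-one | COc1cc([C@@H]2Oc3c(OCc4ccccc4)cc(/C=C/C(=O)c4c(O)cc(OCc5ccccc5)cc4OCc4ccccc4)cc3[C@H]2CO)ccc1OCc1ccccc1 | intermediate
26 | 5,7-bis(benzyloxy)-2-[(2R,3S)-7-benzyloxy-2-(4-benzyloxy-3-methoxyphenyl)-3-(hydroxymethyl)-2,3-dihydro-1-benzofuran-5-yl]-3-hydroxychroman-4-one, mixture at C2'/C3' (not isolated) | COc1cc([C@@H]2Oc3c(OCc4ccccc4)cc(C4Oc5cc(OCc6ccccc6)cc(OCc6ccccc6)c5C(=O)C4O)cc3[C@H]2CO)ccc1OCc1ccccc1 | intermediate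
27 | 5,7-bis(benzyloxy)-2-[(2R,3S)-7-benzyloxy-2-(4-benzyloxy-3-methoxyphenyl)-3-(hydroxymethyl)-2,3-dihydro-1-benzofuran-5-yl]-3-hydroxy-4H-chromen-4-one | COc1cc([C@@H]2Oc3c(OCc4ccccc4)cc(-c4oc5cc(OCc6ccccc6)cc(OCc6ccccc6)c5c(=O)c4O)cc3[C@H]2CO)ccc1OCc1ccccc1 | intermediate
28 | 2,3-dehydrosilychristin, 3,5,7-trihydroxy-2-[(2R,3S)-7-hydroxy-2-(4-hydroxy-3-methoxyphenyl)-3-(hydroxymethyl)-2,3-dihydro-1-benzofuran-5-yl]-4H-chromen-4-one | COc1cc([C@@H]2Oc3c(O)cc(-c4oc5cc(O)cc(O)c5c(=O)c4O)cc3[C@H]2CO)ccc1O | target

## Step count and least certain steps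

Total step count: 16. Longest linear sequence: 15 steps (steps 1–12 and 14–16, from 1 to 28). Step 13 is the only step off the main line.

**Step 9 (key step).** While the mixture warms, the aryne, the not yet eliminated aryllithium and the cyclised C7 aryllithium coexist. The aryne may therefore be consumed between molecules faster than the aggregated lithium alkoxide closes the ring. The aliphatic silyl group may also shift to the secondary alkoxide, after which the primary oxygen would close the ring instead.

The fallback uses no aryne. The C7 oxygen is carried from the start and O1–C7a is made by palladium catalysis. It sets out from 7 and 10 and returns at 20.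
- Commercial methyl 4-amino-3-hydroxybenzoate F1 is O-benzylated (BnBr, K2CO3, DMF) to methyl 4-amino-3-(benzyloxy)benzoate F2.
- The operations of steps 1–8 are repeated on this series: iodination to methyl 4-amino-3-(benzyloxy)-5-iodobenzoate F3, and diazotisation–bromination through the diazonium salt F4 to methyl 3-(benzyloxy)-4-bromo-5-iodobenzoate F5.
- Zinc enolate coupling gives the tert-butyl ester F6, and acidolysis gives the arylacetic acid F7.
- Acylation of 7 through the mixed anhydride F8 gives the imide F9. The boron aldol with 10 through the enolate F10 gives the syn adduct F11.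
- LiBH4 reduction gives the triol F12, and double silylation gives the bromo alcohol F13.
- Intramolecular C–O coupling of F13 (Pd(OAc)2, 2-(di-tert-butylphosphino)-1,1'-binaphthyl, Cs2CO3, toluene, 70 °C) closes ring D at C7a without touching C2 or C3 and should give 20 directly.

**Step 3.** Oxidative addition may not discriminate fully between the iodide and the neighbouring bromide under an active phosphine, which would lead to double coupling or loss of bromine. The ortho bromine may also slow the coupling so that protodehalogenation competes.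

The fallback sets out from 4 and returns at 6. Copper-catalysed arylation of di-tert-butyl malonate (CuI, 2-picolinic acid, Cs2CO3, dioxane, rt → 50 °C), which touches only aryl iodides, gives di-tert-butyl 2-[2-bromo-3-fluoro-5-(methoxycarbonyl)phenyl]malonate F14. CF3CO2H in CH2Cl2 gives the malonic acid F15, which loses CO2 in toluene at 100 °C to give 6.

**Step 6.** The aldol addition may reverse, and the doubly activated α-carbon may epimerise during reaction or work-up. An enolate crowded by the ortho bromine may also add slowly to the electron-rich aldehyde; each of these would erode conversion or the diastereomer ratio.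

The fallback sets out from 6 and returns at 13. The acid is coupled (EDC·HCl, DMAP, CH2Cl2) with commercial (R)-4-benzyl-1,3-thiazolidine-2-thione F16 to the N-acyl thiazolidinethione F17. TiCl4, i-Pr2NEt and N-methylpyrrolidinone in CH2Cl2 at −78 °C give the chlorotitanium enolate F18, whose more Lewis-acidic, covalent transition state should add to 10 with the same facial sense to give the syn adduct F19. LiBH4 then removes the thione auxiliary and reduces the ester, giving 13.

**Step 15.** The 2'-phenoxide may attack the α-carbon of the oxygenated enone, a five-ring closure to an aurone that the alkoxy group next to the carbonyl is known to favour.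

The fallback sets out from 25 and returns at 27. Oxidative cyclisation (I2 cat., DMSO, 120 °C), which gives only the six-membered ring, leads to 5,7-bis(benzyloxy)-2-[(2R,3S)-7-benzyloxy-2-(4-benzyloxy-3-methoxyphenyl)-3-(hydroxymethyl)-2,3-dihydro-1-benzofuran-5-yl]-4H-chromen-4-one F20. Dimethyldioxirane (acetone–CH2Cl2, 0 °C) gives the 2',3'-epoxide F21, which opens with TsOH (cat.) to 27.

**Step 16.** Hydrogenolysis may go on to the benzylic C2–O1 bond of ring D, or saturation of C2'=C3' may set in once the benzyl ethers are gone, since the last debenzylations are slowed by the free phenols binding to the catalyst.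

The fallback sets out from 27 and arrives at 28 without new compounds. It uses non-reductive Lewis-acid debenzylation with a cation scavenger (BCl3, pentamethylbenzene, CH2Cl2, −78 °C, methanol quench).

## Further compounds

F1 | step 9 | methyl 4-amino-3-hydroxybenzoate (bought) | COC(=O)c1ccc(N)c(O)c1
F2 | step 9 | methyl 4-amino-3-(benzyloxy)benzoate | COC(=O)c1ccc(N)c(OCc2ccccc2)c1
F3 | step 9 | methyl 4-amino-3-(benzyloxy)-5-iodobenzoate | COC(=O)c1cc(I)c(N)c(OCc2ccccc2)c1
F4 | step 9 | 2-(benzyloxy)-6-iodo-4-(methoxycarbonyl)benzenediazonium bromide | COC(=O)c1cc(I)c([N+]#N)c(OCc2ccccc2)c1.[Br-]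
F5 | step 9 | methyl 3-(benzyloxy)-4-bromo-5-iodobenzoate | COC(=O)c1cc(I)c(Br)c(OCc2ccccc2)c1
F6 | step 9 | methyl 3-(benzyloxy)-4-bromo-5-(2-tert-butoxy-2-oxoethyl)benzoate | COC(=O)c1cc(CC(=O)OC(C)(C)C)c(Br)c(OCc2ccccc2)c1
F7 | step 9 | 2-[3-(benzyloxy)-2-bromo-5-(methoxycarbonyl)phenyl]acetic acid | COC(=O)c1cc(CC(=O)O)c(Br)c(OCc2ccccc2)c1
F8 | step 9 | mixed anhydride of F7 with pivalic acid | COC(=O)c1cc(CC(=O)OC(=O)C(C)(C)C)c(Br)c(OCc2ccccc2)c1
F9 | step 9 | methyl 3-{2-[(4R)-4-benzyl-2-oxo-1,3-oxazolidin-3-yl]-2-oxoethyl}-5-(benzyloxy)-4-bromobenzoate | COC(=O)c1cc(CC(=O)N2[C@H](Cc3ccccc3)COC2=O)c(Br)c(OCc2ccccc2)c1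
F10 | step 9 | Z dibutylboron enolate of F9 | CCCCB(CCCC)O/C(=C\c1cc(C(=O)OC)cc(OCc2ccccc2)c1Br)N1[C@H](Cc2ccccc2)COC1=O
F11 | step 9 | (4R)-4-benzyl-3-[(2R,3R)-3-(4-benzyloxy-3-methoxyphenyl)-2-(3-benzyloxy-2-bromo-5-methoxycarbonylphenyl)-3-hydroxypropanoyl]-1,3-oxazolidin-2-one | COc1cc([C@H](O)[C@H](C(=O)N2[C@H](Cc3ccccc3)COC2=O)c2cc(C(=O)OC)cc(OCc3ccccc3)c2Br)ccc1OCc1ccccc1
F12 | step 9 | (1R,2S)-1-(4-benzyloxy-3-methoxyphenyl)-2-[3-benzyloxy-2-bromo-5-(hydroxymethyl)phenyl]propane-1,3-diol | COc1cc([C@H](O)[C@H](CO)c2cc(CO)cc(OCc3ccccc3)c2Br)ccc1OCc1ccccc1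
F13 | step 9 | (1R,2S)-1-(4-benzyloxy-3-methoxyphenyl)-2-[3-benzyloxy-2-bromo-5-(triisopropylsilyloxymethyl)phenyl]-3-(triisopropylsilyloxy)propan-1-ol | COc1cc([C@H](O)[C@H](CO[Si](C(C)C)(C(C)C)C(C)C)c2cc(CO[Si](C(C)C)(C(C)C)C(C)C)cc(OCc3ccccc3)c2Br)ccc1OCc1ccccc1
F14 | step 3 | di-tert-butyl 2-[2-bromo-3-fluoro-5-(methoxycarbonyl)phenyl]malonate | COC(=O)c1cc(F)c(Br)c(C(C(=O)OC(C)(C)C)C(=O)OC(C)(C)C)c1
F15 | step 3 | 2-[2-bromo-3-fluoro-5-(methoxycarbonyl)phenyl]malonic acid | COC(=O)c1cc(F)c(Br)c(C(C(=O)O)C(=O)O)c1
F16 | step 6 | (R)-4-benzyl-1,3-thiazolidine-2-thione (bought) | S=C1N[C@H](Cc2ccccc2)CS1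
F17 | step 6 | methyl 3-{2-[(4R)-4-benzyl-2-thioxo-1,3-thiazolidin-3-yl]-2-oxoethyl}-4-bromo-5-fluorobenzoate | COC(=O)c1cc(F)c(Br)c(CC(=O)N2[C@H](Cc3ccccc3)CSC2=S)c1
F18 | step 6 | Z trichlorotitanium enolate of F17 | Cl[Ti](Cl)(Cl)O/C(=C\c1cc(C(=O)OC)cc(F)c1Br)N1[C@H](Cc2ccccc2)CSC1=S
F19 | step 6 | (2R,3R)-syn aldol adduct of F17 with 10 | COc1cc([C@H](O)[C@H](C(=O)N2[C@H](Cc3ccccc3)CSC2=S)c2cc(C(=O)OC)cc(F)c2Br)ccc1OCc1ccccc1
F20 | step 15 | 5,7-bis(benzyloxy)-2-[(2R,3S)-7-benzyloxy-2-(4-benzyloxy-3-methoxyphenyl)-3-(hydroxymethyl)-2,3-dihydro-1-benzofuran-5-yl]-4H-chromen-4-one | COc1cc([C@@H]2Oc3c(OCc4ccccc4)cc(-c4cc(=O)c5c(OCc6ccccc6)cc(OCc6ccccc6)cc5o4)cc3[C@H]2CO)ccc1OCc1ccccc1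
F21 | step 15 | 2',3'-epoxide of F20 | COc1cc([C@@H]2Oc3c(OCc4ccccc4)cc(C45OC4C(=O)c4c(OCc6ccccc6)cc(OCc6ccccc6)cc4O5)cc3[C@H]2CO)ccc1OCc1ccccc1
F0 | step 16 | none | none
A1 | alternative 1 | (E)-2-(benzyloxy)-3-[3,5-bis(benzyloxy)phenoxy]-3-[(2R,3S)-7-benzyloxy-2-(4-benzyloxy-3-methoxyphenyl)-3-(benzyloxymethyl)-2,3-dihydro-1-benzofuran-5-yl]acrylic acid | COc1cc([C@@H]2Oc3c(OCc4ccccc4)cc(/C(Oc4cc(OCc5ccccc5)cc(OCc5ccccc5)c4)=C(\OCc4ccccc4)C(=O)O)cc3[C@H]2COCc2ccccc2)ccc1OCc1ccccc1
A2 | alternative 1 | hexa-O-benzyl 2,3-dehydrosilychristin | COc1cc([C@@H]2Oc3c(OCc4ccccc4)cc(-c4oc5cc(OCc6ccccc6)cc(OCc6ccccc6)c5c(=O)c4OCc4ccccc4)cc3[C@H]2COCc2ccccc2)ccc1OCc1ccccc1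
A3 | alternative 2 | 2-(benzyloxy)-4-bromo-6-[2-(tert-butyldimethylsilyloxy)-1-(4-methylphenylsulfonyl)ethyl]phenol (racemic) | Cc1ccc(S(=O)(=O)C(CO[Si](C)(C)C(C)(C)C)c2cc(Br)cc(OCc3ccccc3)c2O)cc1
A4 | alternative 2 | (2R,5R)-1-(4-benzyloxy-3-methoxybenzyl)-2,5-dimethylthiolan-1-ium triflate | C[C@@H]1CC[C@@H](C)[S+]1Cc1ccc(OCc2ccccc2)c(OC)c1.[O-]S(=O)(=O)C(F)(F)F
A5 | alternative 2 | (2R,3S)-7-benzyloxy-2-(4-benzyloxy-3-methoxyphenyl)-5-bromo-3-(tert-butyldimethylsilyloxymethyl)-2,3-dihydro-1-benzofuran | COc1cc([C@@H]2Oc3c(OCc4ccccc4)cc(Br)cc3[C@H]2CO[Si](C)(C)C(C)(C)C)ccc1OCc1ccccc1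
A6 | alternative 3 | (R)-8-benzyloxy-2-(4-benzyloxy-3-methoxyphenyl)-6-bromo-2H-chromene | COc1cc([C@@H]2Oc3c(OCc4ccccc4)cc(Br)cc3C=C2)ccc1OCc1ccccc1
A7 | alternative 3 | trans-7-benzyloxy-2-(4-benzyloxy-3-methoxyphenyl)-5-bromo-3-(dimethoxymethyl)-2,3-dihydro-1-benzofuran | COc1cc([C@@H]2Oc3c(OCc4ccccc4)cc(Br)cc3[C@H]2C(OC)OC)ccc1OCc1ccccc1
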